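**Assumptions**
- The SMILES is read as the (1S,3R,4R,6Z,8S,12S,13R,14R) isomer. Cembrane numbering is used throughout (C1–C14 ring; C15 bears C16 = lactone carbonyl and C17 = exocyclic CH2; C18, C19, C20 = methyls on C4, C8, C12).
- In step 4 the (S)-BINAP complex is taken to add H2 to the same face of the allylic-alcohol frame as it does with geraniol; this sense is assumed by analogy and would have to be confirmed on the product.

**Retrosynthetic overview**
- Epoxide last: the 3,4-epoxide comes from the E-C3=C4 alkene of the finished cembranolide; the cis-γ-lactone comes from oxidizing C16 and closing onto O14.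
- The 14-membered ring comes from the C1–C2 bond, the bond made in cembrane biosynthesis: a geranyl-type allyl cation (C2–C4) is captured by the C1=C15 alkene, which carries CH2SiMe3 (future C17) and CH2O (future C16).
- The open-chain precursor comes from a vinylogous aldol (C13–C14) between a C13 aldehyde and a 3-(silylmethyl)-2-silyloxyfuran, followed by reduction of the butenolide.
- The aldehyde comes from geraniol (Sharpless epoxidation sets C8, allylic oxidation and asymmetric hydrogenation set C12, epoxy chloride gives the alkyne) and a C5 bromo-chloride joined at C5–C6.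
- Order of ring formation: carbocycle, then lactone, then epoxide; the C6≡C7 alkyne is reduced to the Z-alkene after ring closure.

**Route**

Step 1
Reactants: 1 geraniol
Product: 2 [(2S,3S)-3-methyl-3-(4-methylpent-3-en-1-yl)oxiran-2-yl]methanol
Conditions: Ti(OiPr)4 (5 mol%), L-(+)-diethyl tartrate (6 mol%), t-BuOOH, 4 Å MS, CH2Cl2, −20 °C
Reagents that add atoms: tert-butyl hydroperoxide CC(C)(C)OO
Why: Katsuki–Sharpless asymmetric epoxidation touches only the allylic-alcohol alkene and with L-(+)-tartrate gives the (2S,3S)-epoxide, whose quaternary carbon becomes C8 (S).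

Step 2
Reactants: 2 (2S,3S)-epoxygeraniol
Product: 3 (2R,3S)-2-(chloromethyl)-3-methyl-3-(4-methylpent-3-en-1-yl)oxirane
Conditions: PPh3, CCl4, reflux
Reagents that add atoms: carbon tetrachloride ClC(Cl)(Cl)Cl
Why: Appel chlorination replaces the primary hydroxyl under neutral conditions that leave the epoxide and both stereocenters untouched (the descriptor at C2 changes only because CH2Cl outranks the ring carbon).

Step 3
Reactants: 3 epoxy chloride
Product: 4 (2E)-5-[(2S,3R)-3-(chloromethyl)-2-methyloxiran-2-yl]-2-methylpent-2-en-1-ol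
Conditions: SeO2 (20 mol%), t-BuOOH, CH2Cl2, 0 → 23 °C
Reagents that add atoms: tert-butyl hydroperoxide CC(C)(C)OO
Why: SeO2 allylic oxidation (ene reaction then [2,3]-shift) hydroxylates the E-methyl group of the only alkene and gives the E-allylic alcohol (future C13).

Step 4
Reactants: 4 E-allylic alcohol
Product: 5 (2S)-5-[(2S,3R)-3-(chloromethyl)-2-methyloxiran-2-yl]-2-methylpentan-1-ol
Conditions: H2 (30 atm), Ru(OAc)2[(S)-BINAP] (1 mol%), MeOH, 25 °C
Reagents that add atoms: none
Why: Noyori asymmetric hydrogenation of an allylic alcohol, in which the Ru-bound alkoxide directs hydride to one face of the trisubstituted alkene and sets C12 (S), while the epoxide and C–Cl bond are inert to this catalyst.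

Step 5
Reactants: 5 saturated epoxy chloride alcohol
Product: 6 (2S,6S)-2,6-dimethyloct-7-yne-1,6-diol
Conditions: n-BuLi (4.2 equiv), THF, −35 → 0 °C; aq. NH4Cl
Reagents that add atoms: none
Why: Base-induced eliminative opening of the 2,3-epoxy chloride followed by dehydrochlorination (Yadav–Takano alkyne synthesis) gives the terminal alkyne and tertiary alcohol without breaking the C8–O bond, so C8 keeps the Sharpless configuration (S).

Step 6
Reactants: 7 prenyl chloride (1-chloro-3-methylbut-2-ene)
Product: 8 (2E)-4-chloro-2-methylbut-2-en-1-ol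
Conditions: SeO2 (cat.), t-BuOOH, CH2Cl2, 23 °C
Reagents that add atoms: tert-butyl hydroperoxide CC(C)(C)OO
Why: SeO2 allylic oxidation is E-selective for trisubstituted alkenes, which fixes the E geometry of the future C3=C4 unit.

Step 7
Reactants: 8 (2E)-4-chloro-2-methylbut-2-en-1-ol
Product: 9 (2E)-1-bromo-4-chloro-2-methylbut-2-ene
Conditions: PBr3, Et2O, 0 °C
Reagents that add atoms: phosphorus tribromide BrP(Br)Br
Why: PBr3 converts the primary allylic alcohol to the bromide by SN2 displacement of the phosphite ester with retention of alkene geometry.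

Step 8
Reactants: 6 alkynyl diol; 9 bromo chloride
Product: 10 (2S,6S,10E)-12-chloro-2,6,10-trimethyldodec-10-en-7-yne-1,6-diol
Conditions: CuI (20 mol%), K2CO3, DMF, 23 °C, 9 (2 equiv)
Reagents that add atoms: none
Why: Copper-acetylide SN2 alkylation of the allylic bromide, which is displaced much faster than the allylic chloride, forms the C5–C6 bond of the skipped enyne and tolerates both free hydroxyls.

Step 9
Reactants: 10 enyne chloro diol
Product: 11 (2S,6S,10E)-12-chloro-6-hydroxy-2,6,10-trimethyldodec-10-en-7-ynal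
Conditions: TEMPO (10 mol%), PhI(OAc)2, CH2Cl2, 23 °C
Reagents that add atoms: none
Why: TEMPO/PhI(OAc)2 (oxoammonium) oxidation is selective for the primary alcohol, cannot oxidize the tertiary one and does not epimerize the α-methyl aldehyde.

Step 10
Reactants: 12 furan-2(5H)-one
Product: 14 3-bromofuran-2(5H)-one, via trans-3,4-dibromo lactone 13 (not isolated)
Conditions: Br2, CH2Cl2, 0 → 23 °C; then Et3N, 0 °C
Reagents that add atoms: bromine BrBr
Why: Anti addition of Br2 to the butenolide followed by amine-induced E1cB loss of HBr (bromination–dehydrobromination) gives the α-bromo butenolide.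

Step 11
Reactants: 14 3-bromofuran-2(5H)-one; 15 (trimethylsilyl)methylmagnesium chloride
Product: 16 3-[(trimethylsilyl)methyl]furan-2(5H)-one
Conditions: 15, ZnCl2, THF, 0 °C; then 14, Pd(PPh3)4 (5 mol%), THF, 50 °C
Reagents that add atoms: none
Why: Negishi cross-coupling of the vinylic bromide with an alkylzinc that has no β-hydrogen and is too weakly basic to attack or deprotonate the lactone.

Step 12
Reactants: 16 3-[(trimethylsilyl)methyl]furan-2(5H)-one
Product: 17 triisopropyl({3-[(trimethylsilyl)methyl]furan-2-yl}oxy)silane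
Conditions: iPr3SiOTf, Et3N, CH2Cl2, 0 °C
Reagents that add atoms: triisopropylsilyl trifluoromethanesulfonate CC(C)[Si](OS(=O)(=O)C(F)(F)F)(C(C)C)C(C)C
Why: Soft enolization and O-silylation of the butenolide gives the aromatic 2-silyloxyfuran, a vinylogous silyl ketene acetal.

Step 13
Reactants: 11 aldehyde; 17 silyloxyfuran
Product: 18 (5R)-5-[(1R,2S,6S,10E)-12-chloro-1,6-dihydroxy-2,6,10-trimethyldodec-10-en-7-yn-1-yl]-3-[(trimethylsilyl)methyl]furan-2(5H)-one
Conditions: BF3·OEt2, CH2Cl2, −78 °C; aq. NaHCO3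
Reagents that add atoms: none
Why: Vinylogous Mukaiyama aldol reaction at C5 of the silyloxyfuran through an open transition state, in which Felkin–Anh attack on the α-methyl aldehyde sets C13 (R, 12,13-syn) and the usual threo preference of 2-silyloxyfurans under BF3 sets C14 (R, 13,14-syn); minor diastereomers are removed by chromatography.

Step 14
Reactants: 18 aldol butenolide
Product: 19 (5R)-5-[(1R,2S,6S,10E)-12-chloro-6-hydroxy-2,6,10-trimethyl-1-(triethylsilyloxy)dodec-10-en-7-yn-1-yl]-3-[(trimethylsilyl)methyl]furan-2(5H)-one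
Conditions: Et3SiCl, imidazole, DMF, 0 °C
Reagents that add atoms: chlorotriethylsilane CC[Si](Cl)(CC)CC
Why: Silylation of the secondary alcohol (the tertiary propargylic one does not react) masks O13 so that only O14 can lactonize later.

Step 15
Reactants: 19 silyl-protected butenolide
Product: 20 (2E,4R,5R,6S,10S,14E)-16-chloro-6,10,14-trimethyl-5-(triethylsilyloxy)-2-[(trimethylsilyl)methyl]hexadeca-2,14-dien-11-yne-1,4,10-triol
Conditions: iBu2AlH (4 equiv), CH2Cl2, −78 → −20 °C; aq. KNaC4H4O6
Reagents that add atoms: none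
Why: 1,2-Reduction of the butenolide by iBu2AlH opens it to the ene-1,4-diol with C16 cis to C14, which turns the conjugated silane into an electron-rich 2-(silylmethyl)allyl nucleophile and takes the C14–O bond out of the alkene plane.

Step 16
Reactants: 20 open-chain allylsilane allylic chloride
Product: 23 (1S,3E,8S,12S,13R,14R)-13-(triethylsilyloxy)cembra-3,15(17)-dien-6-yne-8,14,16-triol, via tris(trimethylsilyl) ether 21 (not isolated), via cyclized silyl ether 22 (not isolated)
Conditions: (Me3Si)2NH, Me3SiOTf (1 mol%), CH2Cl2, 23 °C, evaporate; then add over 10 h to ZnCl2·OEt2 (3 equiv), CH2Cl2 (1 mM), −40 °C; then K2CO3, MeOH, 0 °C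
Reagents that add atoms: none
Why: Proposed new method: ZnCl2 ionizes the geranyl-type primary allylic chloride to the E-configured C2–C4 allyl cation, whose primary terminus is captured at C1 by the tethered 2-(silylmethyl)allyl unit in an SE2′ (Hosomi–Sakurai-type) cation–olefin closure of the 14-membered ring, the β-silyl cation collapsing only to the C15=C17 methylene with loss of Me3SiCl; allylic 1,3-strain with the cis CH2O group holds H14 in the alkene plane and C2 adds anti to the C13 branch through an antiperiplanar C13–C14–C1–C2 ring torsion, which gives 1S; the alkyne cannot form a small ring with the cation and high dilution suppresses oligomers; the closest known reactions are the intermolecular ZnCl2-mediated coupling of prenyl-type chlorides with allylsilanes and Lewis-acid macrocyclizations of polyprenyl derivatives onto a terminal alkene.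

Step 17
Reactants: 23 cycloalkyne triol
Product: 24 (1S,3E,6Z,8S,12S,13R,14R)-13-(triethylsilyloxy)cembra-3,6,15(17)-triene-8,14,16-triol
Conditions: H2 (1 atm), Pd/CaCO3 poisoned with Pb(OAc)2, quinoline, EtOAc, 23 °C
Reagents that add atoms: none
Why: Lindlar-type syn semi-hydrogenation of the ring alkyne gives the 6Z alkene and leaves the trisubstituted and 1,1-disubstituted alkenes alone.

Step 18
Reactants: 24 Z-alkene triol
Product: 26 (1S,3E,6Z,8S,12S,13R,14R)-8-hydroxy-13-(triethylsilyloxy)cembra-3,6,15(17)-trien-16,14-olide, via lactol 25 (not isolated)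
Conditions: TEMPO (20 mol%), PhI(OAc)2 (2.5 equiv), CH2Cl2, 23 °C
Reagents that add atoms: none
Why: Oxidative lactonization of a 2-methylene-1,4-diol, in which the primary allylic alcohol is oxidized to the enal, the C14 hydroxyl closes the lactol and a second oxidation gives the cis-fused α-methylene-γ-lactone, O13 being blocked as its silyl ether.

Step 19
Reactants: 26 silyl-protected lactone
Product: 27 (1S,3E,6Z,8S,12S,13R,14R)-8,13-dihydroxycembra-3,6,15(17)-trien-16,14-olide
Conditions: HF·pyridine, pyridine, THF, 0 °C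
Reagents that add atoms: none
Why: Fluoride-driven cleavage of the Si–O bond frees the C13 hydroxyl before the acid-sensitive epoxide is present.

Step 20
Reactants: 27 trienolide diol
Product: 28 (1S,3R,4R,6Z,8S,12S,13R,14R)-3,4-epoxy-8,13-dihydroxycembra-6,15(17)-dien-16,14-olide (target)
Conditions: Shi ketone from D-fructose (30 mol%), KHSO5 (as 2KHSO5·KHSO4·K2SO4), K2CO3, Bu4NHSO4, MeCN–CH2(OMe)2–aq. Na2B4O7, 0 °C
Reagents that add atoms: potassium peroxymonosulfate [K+].[O-]S(=O)(=O)OO
Why: Shi asymmetric epoxidation, in which the electrophilic chiral dioxirane picks the electron-rich E-trisubstituted C3=C4 alkene over the hindered Z-alkene and the conjugated methylene and its spiro transition state delivers oxygen to the face that gives the (3R,4R)-epoxide.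

**Compound list**

1 | geraniol, (2E)-3,7-dimethylocta-2,6-dien-1-ol | CC(C)=CCC/C(C)=C/CO | starting material
2 | [(2S,3S)-3-methyl-3-(4-methylpent-3-en-1-yl)oxiran-2-yl]methanol | CC(C)=CCC[C@]1(C)O[C@H]1CO | intermediate
3 | (2R,3S)-2-(chloromethyl)-3-methyl-3-(4-methylpent-3-en-1-yl)oxirane | CC(C)=CCC[C@]1(C)O[C@H]1CCl | intermediate
4 | (2E)-5-[(2S,3R)-3-(chloromethyl)-2-methyloxiran-2-yl]-2-methylpent-2-en-1-ol | OC/C(C)=C/CC[C@]1(C)O[C@H]1CCl | intermediate
5 | (2S)-5-[(2S,3R)-3-(chloromethyl)-2-methyloxiran-2-yl]-2-methylpentan-1-ol | OC[C@@H](C)CCC[C@]1(C)O[C@H]1CCl | intermediate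
6 | (2S,6S)-2,6-dimethyloct-7-yne-1,6-diol | OC[C@@H](C)CCC[C@](C)(O)C#C | intermediate
7 | prenyl chloride, 1-chloro-3-methylbut-2-ene | CC(C)=CCCl | starting material
8 | (2E)-4-chloro-2-methylbut-2-en-1-ol | OC/C(C)=C/CCl | intermediate
9 | (2E)-1-bromo-4-chloro-2-methylbut-2-ene | BrC/C(C)=C/CCl | intermediate
10 | (2S,6S,10E)-12-chloro-2,6,10-trimethyldodec-10-en-7-yne-1,6-diol | OC[C@@H](C)CCC[C@](C)(O)C#CC/C(C)=C/CCl | intermediate
11 | (2S,6S,10E)-12-chloro-6-hydroxy-2,6,10-trimethyldodec-10-en-7-ynal | O=C[C@@H](C)CCC[C@](C)(O)C#CC/C(C)=C/CCl | intermediate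
12 | furan-2(5H)-one | O=C1OCC=C1 | starting material
13 | trans-3,4-dibromodihydrofuran-2(3H)-one (racemic; not isolated) | O=C1OC[C@@H](Br)[C@@H]1Br | intermediate
14 | 3-bromofuran-2(5H)-one | O=C1OCC=C1Br | intermediate
15 | (trimethylsilyl)methylmagnesium chloride | C[Si](C)(C)C[Mg]Cl | starting material
16 | 3-[(trimethylsilyl)methyl]furan-2(5H)-one | C[Si](C)(C)CC1=CCOC1=O | intermediate
17 | triisopropyl({3-[(trimethylsilyl)methyl]furan-2-yl}oxy)silane | C[Si](C)(C)Cc1ccoc1O[Si](C(C)C)(C(C)C)C(C)C | intermediate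
18 | (5R)-5-[(1R,2S,6S,10E)-12-chloro-1,6-dihydroxy-2,6,10-trimethyldodec-10-en-7-yn-1-yl]-3-[(trimethylsilyl)methyl]furan-2(5H)-one | C[Si](C)(C)CC1=C[C@@H](OC1=O)[C@H](O)[C@@H](C)CCC[C@](C)(O)C#CC/C(C)=C/CCl | intermediate
19 | (5R)-5-[(1R,2S,6S,10E)-12-chloro-6-hydroxy-2,6,10-trimethyl-1-(triethylsilyloxy)dodec-10-en-7-yn-1-yl]-3-[(trimethylsilyl)methyl]furan-2(5H)-one | C[Si](C)(C)CC1=C[C@@H](OC1=O)[C@H](O[Si](CC)(CC)CC)[C@@H](C)CCC[C@](C)(O)C#CC/C(C)=C/CCl | intermediate
20 | (2E,4R,5R,6S,10S,14E)-16-chloro-6,10,14-trimethyl-5-(triethylsilyloxy)-2-[(trimethylsilyl)methyl]hexadeca-2,14-dien-11-yne-1,4,10-triol (C16 hydroxymethyl cis to C14) | C[Si](C)(C)C/C(CO)=C/[C@@H](O)[C@H](O[Si](CC)(CC)CC)[C@@H](C)CCC[C@](C)(O)C#CC/C(C)=C/CCl | intermediate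
21 | 1,4,10-tris-O-(trimethylsilyl) ether of 20 (not isolated) | C[Si](C)(C)C/C(CO[Si](C)(C)C)=C/[C@@H](O[Si](C)(C)C)[C@H](O[Si](CC)(CC)CC)[C@@H](C)CCC[C@](C)(O[Si](C)(C)C)C#CC/C(C)=C/CCl | intermediate
22 | (1S,3E,8S,12S,13R,14R)-13-(triethylsilyloxy)-8,14,16-tris(trimethylsilyloxy)cembra-3,15(17)-dien-6-yne (not isolated) | C=C(CO[Si](C)(C)C)[C@@H]1C/C=C(C)/CC#C[C@@](C)(O[Si](C)(C)C)CCC[C@H](C)[C@@H](O[Si](CC)(CC)CC)[C@@H]1O[Si](C)(C)C | intermediate
23 | (1S,3E,8S,12S,13R,14R)-13-(triethylsilyloxy)cembra-3,15(17)-dien-6-yne-8,14,16-triol | C=C(CO)[C@@H]1C/C=C(C)/CC#C[C@@](C)(O)CCC[C@H](C)[C@@H](O[Si](CC)(CC)CC)[C@@H]1O | intermediate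
24 | (1S,3E,6Z,8S,12S,13R,14R)-13-(triethylsilyloxy)cembra-3,6,15(17)-triene-8,14,16-triol | C=C(CO)[C@@H]1C/C=C(C)/C/C=C\[C@@](C)(O)CCC[C@H](C)[C@@H](O[Si](CC)(CC)CC)[C@@H]1O | intermediate
25 | lactol of 26: (1S,3E,6Z,8S,12S,13R,14R)-14,16-epoxy-13-(triethylsilyloxy)cembra-3,6,15(17)-triene-8,16-diol (C16 epimers; not isolated) | C=C1C(O)O[C@H]2[C@H](O[Si](CC)(CC)CC)[C@@H](C)CCC[C@](C)(O)/C=C\C/C(C)=C/C[C@@H]12 | intermediate
26 | (1S,3E,6Z,8S,12S,13R,14R)-8-hydroxy-13-(triethylsilyloxy)cembra-3,6,15(17)-trien-16,14-olide | C=C1C(=O)O[C@H]2[C@H](O[Si](CC)(CC)CC)[C@@H](C)CCC[C@](C)(O)/C=C\C/C(C)=C/C[C@@H]12 | intermediate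
27 | (1S,3E,6Z,8S,12S,13R,14R)-8,13-dihydroxycembra-3,6,15(17)-trien-16,14-olide | C=C1C(=O)O[C@H]2[C@H](O)[C@@H](C)CCC[C@](C)(O)/C=C\C/C(C)=C/C[C@@H]12 | intermediate
28 | (1S,3R,4R,6Z,8S,12S,13R,14R)-3,4-epoxy-8,13-dihydroxycembra-6,15(17)-dien-16,14-olide | C=C1C(=O)O[C@H]2[C@H](O)[C@@H](C)CCC[C@](C)(O)/C=C\C[C@@]3(C)O[C@@H]3C[C@@H]12 | target

**Step count and risks**

Total: 20 steps. Longest linear sequence: 15 steps from geraniol (steps 1–5, 8, 9, 13–20).

The step most likely to fail is step 16. The ring closure is untested, the allyl cation can eliminate or oligomerize, the allylic silyl ether at C14 can ionize, and the face selectivity at C1 rests on a conformational argument.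

The second is step 20. The macrocycle may expose the wrong face of C3=C4 to the chiral dioxirane, and the Z-alkene next to the tertiary alcohol may compete. The fallback sets out from 23 and epoxidizes before the Z-alkene exists. In 23, C3=C4 is the only electron-rich alkene and the alkyne holds the ring in a different shape. The same Shi ketone and KHSO5 give the epoxy cycloalkyne triol (1S,3R,4R,8S,12S,13R,14R)-3,4-epoxy-13-(triethylsilyloxy)cembr-15(17)-en-6-yne-8,14,16-triol F1. Semi-hydrogenation gives the epoxy Z-alkene triol (1S,3R,4R,6Z,8S,12S,13R,14R)-3,4-epoxy-13-(triethylsilyloxy)cembra-6,15(17)-diene-8,14,16-triol F2. TEMPO/PhI(OAc)2 gives the epoxy lactone silyl ether (1S,3R,4R,6Z,8S,12S,13R,14R)-3,4-epoxy-8-hydroxy-13-(triethylsilyloxy)cembra-6,15(17)-dien-16,14-olide F3. Bu4NF buffered with AcOH (in place of HF·pyridine, to spare the epoxide) removes the silyl group and comes back to the route at 28.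

The third is step 4. The enantioselectivity and sense of Ru–BINAP hydrogenation are less secure for a 2-methyl allylic alcohol than for geraniol, and a C12 epimer would be a remote diastereomer that cannot be separated later. The fallback sets out from 4, which is oxidized with MnO2 in CH2Cl2 to the enal (2E)-5-[(2S,3R)-3-(chloromethyl)-2-methyloxiran-2-yl]-2-methylpent-2-enal F4. F4 is reduced with fermenting baker's yeast (enoate reductase, then alcohol dehydrogenase), a biocatalytic reduction known to turn (E)-2-methylalk-2-enals into (S)-2-methylalkan-1-ols. This comes back to the route at 5.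

**Further compounds**

F1 | step 20 | (1S,3R,4R,8S,12S,13R,14R)-3,4-epoxy-13-(triethylsilyloxy)cembr-15(17)-en-6-yne-8,14,16-triol | C=C(CO)[C@@H]1C[C@H]2O[C@]2(C)CC#C[C@@](C)(O)CCC[C@H](C)[C@@H](O[Si](CC)(CC)CC)[C@@H]1O
F2 | step 20 | (1S,3R,4R,6Z,8S,12S,13R,14R)-3,4-epoxy-13-(triethylsilyloxy)cembra-6,15(17)-diene-8,14,16-triol | C=C(CO)[C@@H]1C[C@H]2O[C@]2(C)C/C=C\[C@@](C)(O)CCC[C@H](C)[C@@H](O[Si](CC)(CC)CC)[C@@H]1O
F3 | step 20 | (1S,3R,4R,6Z,8S,12S,13R,14R)-3,4-epoxy-8-hydroxy-13-(triethylsilyloxy)cembra-6,15(17)-dien-16,14-olide | C=C1C(=O)O[C@H]2[C@H](O[Si](CC)(CC)CC)[C@@H](C)CCC[C@](C)(O)/C=C\C[C@@]3(C)O[C@@H]3C[C@@H]12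
F4 | step 4 | (2E)-5-[(2S,3R)-3-(chloromethyl)-2-methyloxiran-2-yl]-2-methylpent-2-enal | O=C/C(C)=C/CC[C@]1(C)O[C@H]1CCl
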